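**Retrosynthetic overview**
1. The target is numbered as 2-methoxy-6,7-dimethyl-8-aryl-1,4-naphthoquinone, with ring A the quinone, ring B the benzo ring and ring C the 2,4,5-trimethoxyphenyl group on C8. Ring A is the five-membered ring of a 7-aryl-1-indanone enlarged by one atom, C2, the methoxy-bearing carbon between the C1 carbonyl and C3.
2. End game: C2–OMe comes from C2–Br by addition–elimination on a bromoquinone. C4=O comes from C4–H of a 2-bromo-1-naphthol by Teuber oxidation.
3. Key disconnection: C2 is removed as :CBr2 (bonds C1–C2 and C2–C3), which restores the C1–C3 bond of an indanone silyl enol ether.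
4. C8–C1' comes from Suzuki coupling of the indanone 7-triflate. The five-membered ring comes from Fries rearrangement and Friedel–Crafts closure on 2,3-dimethylphenol, whose OH carbon becomes C8, so the carbonyl lies peri to ring C.
5. Ring order: ring B (bought), then the five-membered carbocycle, then ring C attached (bought), then ring A by expansion of the five-membered ring.

Key step: step 6

Assumption: the target SMILES fixes no configuration at the C8–C1' biaryl axis, so the axis is left uncontrolled and all biaryl compounds are taken as racemic about it.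

**Step 1**
Reactants: 1 2,3-dimethylphenol; 2 3-chloropropanoyl chloride
Product: 3 2,3-dimethylphenyl 3-chloropropanoate
Conditions: toluene, reflux, no base, N2 sweep
Reagents that add atoms: none
Why: This is O-acylation of a phenol by an acid chloride, run without base so that HCl leaves as a gas and the β-chloride is not eliminated to the acrylate.

**Step 2**
Reactants: 3 2,3-dimethylphenyl 3-chloropropanoate
Product: 5 7-hydroxy-5,6-dimethyl-2,3-dihydro-1H-inden-1-one, via ortho-acylphenol 4 (not isolated)
Conditions: AlCl3 (3.5 equiv), neat melt, 100 °C then 170 °C; ice/aq. HCl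
Reagents that add atoms: none
Why: A high-temperature Fries rearrangement favours the aluminium-chelated ortho-acyl phenolate at the only free ortho carbon, the same Lewis acid then closes the five-membered ring by intramolecular Friedel–Crafts alkylation at the only free carbon next to the acyl group (a sequence known for 7-hydroxyindan-1-ones), and the internal hydrogen bond of 5 should allow its separation from material formed by para migration.

**Step 3**
Reactants: 5 7-hydroxy-5,6-dimethyl-2,3-dihydro-1H-inden-1-one
Product: 6 5,6-dimethyl-3-oxo-2,3-dihydro-1H-inden-4-yl trifluoromethanesulfonate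
Conditions: Tf2O, pyridine, CH2Cl2, 0 °C → rt
Reagents that add atoms: trifluoromethanesulfonic anhydride, FC(F)(F)S(=O)(=O)OS(=O)(=O)C(F)(F)F
Why: This is O-sulfonylation of a phenol, and the strongly electrophilic anhydride overcomes the hydrogen bond to the peri carbonyl, as is routine for 7-hydroxyindanones.

**Step 4**
Reactants: 6 5,6-dimethyl-3-oxo-2,3-dihydro-1H-inden-4-yl trifluoromethanesulfonate; 7 2,4,5-trimethoxyphenylboronic acid
Product: 8 5,6-dimethyl-7-(2,4,5-trimethoxyphenyl)-2,3-dihydro-1H-inden-1-one
Conditions: Pd(OAc)2 (3 mol %), SPhos (6 mol %), K3PO4, toluene/H2O, 90 °C; 7 used in 1.5-fold excess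
Reagents that add atoms: none
Why: In this Suzuki–Miyaura coupling the ortho carbonyl helps insertion of zerovalent palladium into the C–OTf bond, the bulky electron-rich biarylphosphine is the established ligand type for biaryls with three ortho substituents, and the excess of 7 offsets protodeboronation.

**Step 5**
Reactants: 8 5,6-dimethyl-7-(2,4,5-trimethoxyphenyl)-2,3-dihydro-1H-inden-1-one
Product: 9 trimethyl{[5,6-dimethyl-4-(2,4,5-trimethoxyphenyl)-1H-inden-3-yl]oxy}silane
Conditions: TMSOTf, Et3N, CH2Cl2, 0 °C; taken up in pentane, cold aq. NaHCO3 wash, used directly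
Reagents that add atoms: trimethylsilyl trifluoromethanesulfonate, C[Si](C)(C)OS(=O)(=O)C(F)(F)F
Why: This is soft enolization with O-silylation, and because the ketone has a single enolizable carbon only one silyl enol ether can form.

**Step 6**
Reactants: 9 trimethyl{[5,6-dimethyl-4-(2,4,5-trimethoxyphenyl)-1H-inden-3-yl]oxy}silane; 10 bromoform
Product: 13 2-bromo-6,7-dimethyl-8-(2,4,5-trimethoxyphenyl)naphthalen-1-ol, via dibromocyclopropane 11 (not isolated), via bromodienone 12 (not isolated)
Conditions: CHBr3 (2 equiv), KOtBu (4 equiv, added in portions to 9 and CHBr3), pentane, −78 °C → rt; aq. NH4Cl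
Reagents that add atoms: none
Why: KOtBu deprotonates CHBr3, the tribromomethyl anion loses bromide, and the singlet :CBr2 adds in a concerted cheletropic [2+1] fashion to the enol ether C=C of 9 (the carbons that become C1 and C3), making C1–C2 and C2–C3 at once in the cis-fused cyclopropane 11. Pushed by the siloxy oxygen, 11 then undergoes the disrotatory two-electron electrocyclic opening allowed by the Woodward–Hoffmann–DePuy rule, with the endo bromide leaving as the shared C1–C3 bond breaks; tert-butoxide removes the silyl group from the oxocarbenium ion to give dienone 12, which enolizes through its C4 methylene to the aromatic naphthol 13. The closest known chemistry is the dihalocarbene enlargement of indenes to 2-halonaphthalenes and of silyl enol ethers of cyclic ketones, 1-indanones included, to 2-halo enones and 2-halo-1-naphthols. Ring A is thus not made by cyclization: the three-membered ring closes by cycloaddition, and the six-membered ring appears when the bond common to the three- and five-membered rings is cut. The two stereocentres of 11 are cis because of the ring fusion and disappear on aromatization, so no stereocontrol is needed. The step needs chemoselectivity for the enol ether over rings B and C and over Si–O cleavage or deprotonation of the indene CH2, which is secured because the electrophilic carbene takes the most electron-rich π bond and the base, added in portions to excess and far more acidic CHBr3 in pentane, is consumed by it; the regiochemistry is built in, since the oxygen-bearing carbon must become C1 and the inserted CBr must become C2.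

**Step 7**
Reactants: 13 2-bromo-6,7-dimethyl-8-(2,4,5-trimethoxyphenyl)naphthalen-1-ol
Product: 14 2-bromo-6,7-dimethyl-8-(2,4,5-trimethoxyphenyl)naphthalene-1,4-dione
Conditions: (KSO3)2NO (2.5 equiv), KH2PO4 buffer, acetone/H2O, rt
Reagents that add atoms: dipotassium nitrosodisulfonate (KSO3)2NO, [K+].[K+].[O]N(S(=O)(=O)[O-])S(=O)(=O)[O-]
Why: In this Teuber oxidation one nitroxyl radical abstracts the naphthol hydrogen and a second couples at the free para carbon C4 and collapses to the p-quinone, while C2 is blocked by bromine and the fully O-methylated ring C, which has no free OH, is left alone by this mild one-electron oxidant.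

**Step 8**
Reactants: 14 2-bromo-6,7-dimethyl-8-(2,4,5-trimethoxyphenyl)naphthalene-1,4-dione
Product: 15 2-methoxy-6,7-dimethyl-8-(2,4,5-trimethoxyphenyl)naphthalene-1,4-dione (CNP0272937.0)
Conditions: NaOMe (1.05 equiv), MeOH/THF, 0 °C
Reagents that add atoms: sodium methoxide, C[O-].[Na+]
Why: This is addition–elimination on a haloquinone, in which methoxide attacks C2, the β-carbon of the unhindered C4 enone, and the enolate expels bromide directly, whereas attack at C3 would have to be relayed through the C1 carbonyl crowded by the peri ring C and finds no leaving group there.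

**Compound list**
1 | 2,3-dimethylphenol | Cc1cccc(O)c1C | starting material
2 | 3-chloropropanoyl chloride | ClCCC(Cl)=O | starting material
3 | 2,3-dimethylphenyl 3-chloropropanoate | O=C(CCCl)Oc1cccc(C)c1C | intermediate
4 | 3-chloro-1-(2-hydroxy-3,4-dimethylphenyl)propan-1-one | O=C(CCCl)c1ccc(C)c(C)c1O | intermediate (not isolated)
5 | 7-hydroxy-5,6-dimethyl-2,3-dihydro-1H-inden-1-one | O=C1CCc2cc(C)c(C)c(O)c12 | intermediate
6 | 5,6-dimethyl-3-oxo-2,3-dihydro-1H-inden-4-yl trifluoromethanesulfonate | O=C1CCc2cc(C)c(C)c(OS(=O)(=O)C(F)(F)F)c12 | intermediate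
7 | 2,4,5-trimethoxyphenylboronic acid | COc1cc(OC)c(B(O)O)cc1OC | starting material
8 | 5,6-dimethyl-7-(2,4,5-trimethoxyphenyl)-2,3-dihydro-1H-inden-1-one | O=C1CCc2cc(C)c(C)c(-c3cc(OC)c(OC)cc3OC)c12 | intermediate
9 | trimethyl{[5,6-dimethyl-4-(2,4,5-trimethoxyphenyl)-1H-inden-3-yl]oxy}silane | C[Si](C)(C)OC1=CCc2cc(C)c(C)c(-c3cc(OC)c(OC)cc3OC)c12 | intermediate
10 | bromoform | BrC(Br)Br | starting material
11 | 1,1-dibromo-3,4-dimethyl-2-(2,4,5-trimethoxyphenyl)-1a-(trimethylsilyloxy)-1,1a,6,6a-tetrahydrocyclopropa[a]indene (cis-fused, racemic, one enantiomer drawn) | C[Si](C)(C)O[C@@]12c3c(-c4cc(OC)c(OC)cc4OC)c(C)c(C)cc3C[C@@H]1C2(Br)Br | intermediate (not isolated)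
12 | 2-bromo-6,7-dimethyl-8-(2,4,5-trimethoxyphenyl)naphthalen-1(4H)-one | O=C1C(Br)=CCc2cc(C)c(C)c(-c3cc(OC)c(OC)cc3OC)c12 | intermediate (not isolated)
13 | 2-bromo-6,7-dimethyl-8-(2,4,5-trimethoxyphenyl)naphthalen-1-ol | Oc1c(Br)ccc2cc(C)c(C)c(-c3cc(OC)c(OC)cc3OC)c12 | intermediate
14 | 2-bromo-6,7-dimethyl-8-(2,4,5-trimethoxyphenyl)naphthalene-1,4-dione | O=C1C(Br)=CC(=O)c2cc(C)c(C)c(-c3cc(OC)c(OC)cc3OC)c12 | intermediate
15 | 2-methoxy-6,7-dimethyl-8-(2,4,5-trimethoxyphenyl)naphthalene-1,4-dione | COC1=CC(=O)c2cc(C)c(C)c(-c3cc(OC)c(OC)cc3OC)c2C1=O | target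

**Total step count:** 8
**Longest linear sequence:** 8 steps (1 → 15); compounds 2, 7 and 10 are bought.

**Steps most likely to fail**

1. Step 6 (key step).
- Risk: tert-butoxide may strip the silyl group or deprotonate the doubly activated indene CH2 faster than the carbene is transferred. The peri ring C may slow approach to the double bond. The liberated naphtholate may be alkylated by further carbene in a Reimer–Tiemann manner.
- Fallback: it sets out from 9 and returns at 13, and it inserts the carbon without strong base. A Furukawa-type Simmons–Smith cyclopropanation (Et2Zn, CH2I2, CH2Cl2, 0 °C) should give the halogen-free 3,4-dimethyl-2-(2,4,5-trimethoxyphenyl)-1a-(trimethylsilyloxy)-1,1a,6,6a-tetrahydrocyclopropa[a]indene F1. FeCl3 in DMF (Saegusa ring expansion) oxidizes it to the cyclopropyloxy radical, and β-scission of the shared bond followed by chlorine capture should give 3-chloro-6,7-dimethyl-8-(2,4,5-trimethoxyphenyl)-3,4-dihydronaphthalen-1(2H)-one F2. NaOAc in warm MeOH removes HCl, and the enone tautomerizes to 6,7-dimethyl-8-(2,4,5-trimethoxyphenyl)naphthalen-1-ol F3. Ortho-selective bromination (one equivalent of NBS, catalytic iPr2NH, CH2Cl2, low temperature) then places bromine on C2 and rejoins the route at 13.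

2. Step 2.
- Risk: acyl migration to the free para carbon competes with migration to the ortho carbon, and the hot melt may cause charring or methyl migration.
- Fallback: it sets out from 1 and returns at 5, and it fixes the regiochemistry with a tether. O-alkylation of 1 with 3-chloropropanoic acid (aq. NaOH, reflux) should give 3-(2,3-dimethylphenoxy)propanoic acid F4. Polyphosphoric acid closes it by intramolecular Friedel–Crafts acylation, which the tether can direct only to the ortho carbon, giving 7,8-dimethylchroman-4-one F5. The known AlCl3/NaCl-melt rearrangement of chroman-4-ones (retro-oxa-Michael opening on the aluminium-bound ketone, then closure of the three-carbon arm on carbon) then delivers 5.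

3. Step 8.
- Risk: methoxide may attack the unsubstituted C3, leading to cine substitution or, after reoxidation, to double substitution. Adventitious hydroxide may cleave the new vinylogous ester.
- Fallback: it sets out from 13 and returns at 15, and it forms the C2–O bond at the carbon that carries bromine before the quinone exists. Copper-catalysed Ullmann-type methoxylation of the ortho-bromonaphtholate (CuI, excess NaOMe, DMF/MeOH, 110 °C, as practised on ortho-bromophenols) should give 2-methoxy-6,7-dimethyl-8-(2,4,5-trimethoxyphenyl)naphthalen-1-ol F6. This more electron-rich naphthol is then oxidized at C4 with (KSO3)2NO under the conditions of step 7 to give 15.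

**Further compounds**
F1 | step 6 | 3,4-dimethyl-2-(2,4,5-trimethoxyphenyl)-1a-(trimethylsilyloxy)-1,1a,6,6a-tetrahydrocyclopropa[a]indene (cis-fused, racemic, one enantiomer drawn) | C[Si](C)(C)O[C@@]12c3c(-c4cc(OC)c(OC)cc4OC)c(C)c(C)cc3C[C@@H]1C2
F2 | step 6 | 3-chloro-6,7-dimethyl-8-(2,4,5-trimethoxyphenyl)-3,4-dihydronaphthalen-1(2H)-one (racemic at C3) | O=C1CC(Cl)Cc2cc(C)c(C)c(-c3cc(OC)c(OC)cc3OC)c12
F3 | step 6 | 6,7-dimethyl-8-(2,4,5-trimethoxyphenyl)naphthalen-1-ol | Oc1cccc2cc(C)c(C)c(-c3cc(OC)c(OC)cc3OC)c12
F4 | step 2 | 3-(2,3-dimethylphenoxy)propanoic acid | O=C(O)CCOc1cccc(C)c1C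
F5 | step 2 | 7,8-dimethylchroman-4-one | O=C1CCOc2c(C)c(C)ccc12
F6 | step 8 | 2-methoxy-6,7-dimethyl-8-(2,4,5-trimethoxyphenyl)naphthalen-1-ol | COc1ccc2cc(C)c(C)c(-c3cc(OC)c(OC)cc3OC)c2c1O
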